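Assumption: nerol, 1-(trimethylsilyl)propyne, 2,6-dimethylhydroquinone and but-3-yn-1-ol are bought; C1–C16 below number the side chain from the benzylic carbon, and the target is the (10R,11R) diol.

**Retrosynthetic overview**
- The obvious aryl–C1 bond formation (aryl metal + allylic bromide) and an asymmetric dihydroxylation are both avoided; the final step is global desilylation of 22.
- C5–C6 is the convergent bond: alkyl–alkenyl Negishi coupling of homoallylzinc 21 (arene + C1–C5) with the E vinyl iodide 13 (C6–C16).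
- C1–C2 and the E C2=C3 olefin come from one flask: Zr-catalysed methylalumination of but-3-yn-1-ol, then Pd-catalysed benzylation with bromide 16; the E C6=C7 olefin comes from a second methylalumination/iodination.
- Both stereocentres come from one Sharpless epoxidation of nerol, relayed by a Payne rearrangement (C11–O kept, C10 set by one inversion); C8–C9 is made by opening the terminal epoxide 6 with lithiated propyne 8.
- Rings: the arene is bought; the only rings formed are the oxirane of 2 (step 1) and the transposed oxirane 6 (steps 2–3), opened in step 4.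

**Route**

Step 1
Reactants: 1 nerol, (2Z)-3,7-dimethylocta-2,6-dien-1-ol
Product: 2 [(2S,3R)-3-methyl-3-(4-methylpent-3-en-1-yl)oxiran-2-yl]methanol
Conditions: Ti(OiPr)4 (5 mol%), L-(+)-diethyl tartrate (7.5 mol%), t-BuOOH, 4 Å sieves, CH2Cl2, −20 °C
Reagents that add atoms: tert-butyl hydroperoxide, CC(C)(C)OO
Why: Katsuki–Sharpless asymmetric epoxidation, in which the tetravalent titanium/L-tartrate catalyst epoxidises only the allylic-alcohol olefin from one face, setting C2 (S) and C3 (R) of the cis-epoxide (future C10 and C11) and leaving the remote olefin alone.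

Step 2
Reactants: 2 (2S,3R)-epoxynerol
Product: 4 (2S,3R)-1-(tert-butylsulfanyl)-3,7-dimethyloct-6-ene-2,3-diol, via sodium epoxy alkoxide 3 (not isolated)
Conditions: t-BuSH (slow addition), 0.5 M aq. NaOH, t-BuOH, reflux
Reagents that add atoms: 2-methylpropane-2-thiol, CC(C)(C)S
Why: Payne rearrangement with thiolate trapping, in which the C1 alkoxide opens the epoxide at C2 with inversion and the thiolate captures the unhindered CH2 of terminal epoxide 3, so the tertiary C–O bond (future C11, R) is never broken and the secondary carbinol (future C10) is set by one clean inversion.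

Step 3
Reactants: 4 sulfide diol
Product: 6 (2R)-6-methyl-2-[(2R)-oxiran-2-yl]hept-5-en-2-ol, via sulfonium tetrafluoroborate 5 (not isolated)
Conditions: Me3OBF4 (1.05 equiv), CH2Cl2, 0 °C; then NaH (1.05 equiv), 0 °C
Reagents that add atoms: none
Why: S-methylation makes a sulfonium leaving group and one equivalent of base triggers 3-exo-tet closure by the C2 alkoxide (Sharpless–Masamune C1 activation), touching no stereocentre and leaving no excess base for a reverse Payne rearrangement.

Step 4
Reactants: 6 epoxy alcohol; 7 trimethyl(prop-1-yn-1-yl)silane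
Product: 10 (5R,6R)-6,10-dimethylundec-9-en-1-yne-5,6-diol, via lithiated propyne 8 (not isolated), via silylated alkyne diol 9 (not isolated)
Conditions: 7 (3 equiv), n-BuLi, TMEDA, THF/DMPU, −78 → −20 °C; add 6, −78 → 0 °C; then MeOH, K2CO3, rt
Reagents that add atoms: none
Why: SN2 opening of the terminal epoxide at its CH2 carbon by the propargylic lithium reagent forms C8–C9 without touching either stereocentre (aprotic lithium alkoxide conditions suppress Payne reversal), and methanolysis of the C–Si bond frees the terminal alkyne.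

Step 5
Reactants: 10 alkyne diol
Product: 11 (5R,6R)-6,10-dimethyl-5,6-bis(triethylsilyloxy)undec-9-en-1-yne
Conditions: Et3SiOTf (2.5 equiv), 2,6-lutidine, CH2Cl2, −78 → 0 °C
Reagents that add atoms: triethylsilyl trifluoromethanesulfonate, CC[Si](CC)(CC)OS(=O)(=O)C(F)(F)F
Why: Silyl triflate silylation protects both the secondary and the hindered tertiary hydroxyl, so the organoaluminium and organozinc steps see no O–H.

Step 6
Reactants: 11 bis-silyl ether alkyne
Product: 13 (1E,5R,6R)-1-iodo-2,6,10-trimethyl-5,6-bis(triethylsilyloxy)undeca-1,9-diene, via alkenylalane 12 (not isolated)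
Conditions: Me3Al (3 equiv), Cp2ZrCl2 (0.25 equiv), H2O (1 equiv), CH2Cl2, −20 → 0 °C; then I2, THF, −30 → 0 °C
Reagents that add atoms: trimethylaluminium, C[Al](C)C; iodine, II
Why: Negishi zirconium-catalysed methylalumination adds Me and Al syn across the terminal alkyne with Al on the terminal carbon, and iodinolysis of the C–Al bond with retention gives the E trisubstituted vinyl iodide (future C6=C7).

Step 7
Reactants: 14 2,6-dimethylbenzene-1,4-diol
Product: 15 1,4-bis(tert-butyldimethylsilyloxy)-2,6-dimethylbenzene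
Conditions: t-BuMe2SiCl (2.5 equiv), imidazole, DMF, rt
Reagents that add atoms: tert-butyldimethylsilyl chloride, CC(C)(C)[Si](C)(C)Cl
Why: Standard imidazole-mediated silylation of both phenols gives a symmetric arene stable to radical, organoaluminium and organozinc conditions.

Step 8
Reactants: 15 bis-silyl ether
Product: 16 2-(bromomethyl)-1,4-bis(tert-butyldimethylsilyloxy)-6-methylbenzene
Conditions: NBS (1.0 equiv), AIBN (5 mol%), PhCF3, 80 °C
Reagents that add atoms: N-bromosuccinimide, O=C1CCC(=O)N1Br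
Why: Wohl–Ziegler radical bromination, in which the two methyl groups are equivalent by symmetry so mono-bromination gives a single benzylic bromide, and non-polar radical conditions disfavour ionic ring bromination.

Step 9
Reactants: 17 but-3-yn-1-ol; 16 benzylic bromide
Product: 19 (3E)-5-[2,5-bis(tert-butyldimethylsilyloxy)-3-methylphenyl]-3-methylpent-3-en-1-ol, via alkenylalane 18 (not isolated)
Conditions: 17, Me3Al (3 equiv), Cp2ZrCl2 (0.25 equiv), CH2Cl2, 0 °C → rt; volatiles removed; then 16, Pd(PPh3)4 (5 mol%), THF, rt; aq. potassium sodium tartrate work-up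
Reagents that add atoms: trimethylaluminium, C[Al](C)C
Why: Zirconium-catalysed methylalumination (syn addition, E alane) followed by Negishi benzyl–alkenyl cross-coupling (oxidative addition of the benzylic bromide to zerovalent palladium, transmetalation from aluminium, reductive elimination with retention) builds C1–C2 and the E C2=C3 olefin in one flask.

Step 10
Reactants: 19 homoallylic alcohol
Product: 20 1,4-bis(tert-butyldimethylsilyloxy)-2-[(2E)-5-iodo-3-methylpent-2-en-1-yl]-6-methylbenzene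
Conditions: I2, PPh3, imidazole, CH2Cl2, 0 °C → rt
Reagents that add atoms: iodine, II
Why: Appel-type iodination converts the primary alcohol to the iodide by SN2 displacement of the oxyphosphonium without touching silyl ethers or olefins.

Step 11
Reactants: 20 homoallylic iodide; 13 vinyl iodide
Product: 22 1,4-bis(tert-butyldimethylsilyloxy)-2-methyl-6-[(2E,6E,10R,11R)-3,7,11,15-tetramethyl-10,11-bis(triethylsilyloxy)hexadeca-2,6,14-trien-1-yl]benzene, via alkylzinc iodide 21 (not isolated)
Conditions: 20 (1.4 equiv), Zn dust (activated, BrCH2CH2Br/Me3SiCl), LiCl, THF, 40 °C; then 13, Pd(dppf)Cl2 (5 mol%), THF, 45 °C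
Reagents that add atoms: none
Why: Direct zinc insertion into the primary C–I bond followed by Negishi alkyl–alkenyl cross-coupling forms C5–C6 with retention of the E vinyl iodide geometry, and the mild organozinc tolerates all four silyl ethers.

Step 12
Reactants: 22 tetrasilyl ether
Product: 23 2-[(2E,6E,10R,11R)-10,11-dihydroxy-3,7,11,15-tetramethylhexadeca-2,6,14-trien-1-yl]-6-methylbenzene-1,4-diol
Conditions: Bu4NF (6 equiv), AcOH (6 equiv), degassed THF, 0 → 40 °C, Ar; aq. Na2S2O4 wash
Reagents that add atoms: none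
Why: Fluoride-mediated desilylation cleaves all four Si–O bonds, the AcOH buffer keeps the hydroquinone protonated and unoxidised, and no stereocentre or olefin is affected.

**Compound list**
1 | nerol, (2Z)-3,7-dimethylocta-2,6-dien-1-ol | CC(C)=CCC/C(C)=C\CO | starting material
2 | [(2S,3R)-3-methyl-3-(4-methylpent-3-en-1-yl)oxiran-2-yl]methanol | CC(C)=CCC[C@@]1(C)O[C@H]1CO | intermediate
3 | sodium (2R)-6-methyl-2-[(2R)-oxiran-2-yl]hept-5-en-2-olate | CC(C)=CCC[C@@](C)([O-])[C@H]1CO1.[Na+] | intermediate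
4 | (2S,3R)-1-(tert-butylsulfanyl)-3,7-dimethyloct-6-ene-2,3-diol | CC(C)=CCC[C@@](C)(O)[C@H](O)CSC(C)(C)C | intermediate
5 | tert-butyl[(2S,3R)-2,3-dihydroxy-3,7-dimethyloct-6-en-1-yl]methylsulfonium tetrafluoroborate | CC(C)=CCC[C@@](C)(O)[C@H](O)C[S+](C)C(C)(C)C.F[B-](F)(F)F | intermediate
6 | (2R)-6-methyl-2-[(2R)-oxiran-2-yl]hept-5-en-2-ol | CC(C)=CCC[C@@](C)(O)[C@H]1CO1 | intermediate
7 | trimethyl(prop-1-yn-1-yl)silane | CC#C[Si](C)(C)C | starting material
8 | [3-(trimethylsilyl)prop-2-yn-1-yl]lithium | [Li]CC#C[Si](C)(C)C | intermediate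
9 | (5R,6R)-6,10-dimethyl-1-(trimethylsilyl)undec-9-en-1-yne-5,6-diol | CC(C)=CCC[C@@](C)(O)[C@H](O)CCC#C[Si](C)(C)C | intermediate
10 | (5R,6R)-6,10-dimethylundec-9-en-1-yne-5,6-diol | CC(C)=CCC[C@@](C)(O)[C@H](O)CCC#C | intermediate
11 | (5R,6R)-6,10-dimethyl-5,6-bis(triethylsilyloxy)undec-9-en-1-yne | CC(C)=CCC[C@@](C)(O[Si](CC)(CC)CC)[C@H](O[Si](CC)(CC)CC)CCC#C | intermediate
12 | dimethyl[(1E,5R,6R)-2,6,10-trimethyl-5,6-bis(triethylsilyloxy)undeca-1,9-dien-1-yl]alumane | CC(C)=CCC[C@@](C)(O[Si](CC)(CC)CC)[C@H](O[Si](CC)(CC)CC)CC/C(C)=C/[Al](C)C | intermediate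
13 | (1E,5R,6R)-1-iodo-2,6,10-trimethyl-5,6-bis(triethylsilyloxy)undeca-1,9-diene | CC(C)=CCC[C@@](C)(O[Si](CC)(CC)CC)[C@H](O[Si](CC)(CC)CC)CC/C(C)=C/I | intermediate
14 | 2,6-dimethylbenzene-1,4-diol | Cc1cc(O)cc(C)c1O | starting material
15 | 1,4-bis(tert-butyldimethylsilyloxy)-2,6-dimethylbenzene | Cc1cc(O[Si](C)(C)C(C)(C)C)cc(C)c1O[Si](C)(C)C(C)(C)C | intermediate
16 | 2-(bromomethyl)-1,4-bis(tert-butyldimethylsilyloxy)-6-methylbenzene | BrCc1cc(O[Si](C)(C)C(C)(C)C)cc(C)c1O[Si](C)(C)C(C)(C)C | intermediate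
17 | but-3-yn-1-ol | C#CCCO | starting material
18 | dimethyl{(1E)-4-[(dimethylalumanyl)oxy]-2-methylbut-1-en-1-yl}alumane | C[Al](C)/C=C(\C)CCO[Al](C)C | intermediate
19 | (3E)-5-[2,5-bis(tert-butyldimethylsilyloxy)-3-methylphenyl]-3-methylpent-3-en-1-ol | OCC/C(C)=C/Cc1cc(O[Si](C)(C)C(C)(C)C)cc(C)c1O[Si](C)(C)C(C)(C)C | intermediate
20 | 1,4-bis(tert-butyldimethylsilyloxy)-2-[(2E)-5-iodo-3-methylpent-2-en-1-yl]-6-methylbenzene | ICC/C(C)=C/Cc1cc(O[Si](C)(C)C(C)(C)C)cc(C)c1O[Si](C)(C)C(C)(C)C | intermediate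
21 | {(3E)-5-[2,5-bis(tert-butyldimethylsilyloxy)-3-methylphenyl]-3-methylpent-3-en-1-yl}(iodo)zinc | I[Zn]CC/C(C)=C/Cc1cc(O[Si](C)(C)C(C)(C)C)cc(C)c1O[Si](C)(C)C(C)(C)C | intermediate
22 | 1,4-bis(tert-butyldimethylsilyloxy)-2-methyl-6-[(2E,6E,10R,11R)-3,7,11,15-tetramethyl-10,11-bis(triethylsilyloxy)hexadeca-2,6,14-trien-1-yl]benzene | CC(C)=CCC[C@@](C)(O[Si](CC)(CC)CC)[C@H](O[Si](CC)(CC)CC)CC/C(C)=C/CC/C(C)=C/Cc1cc(O[Si](C)(C)C(C)(C)C)cc(C)c1O[Si](C)(C)C(C)(C)C | intermediate
23 | 2-[(2E,6E,10R,11R)-10,11-dihydroxy-3,7,11,15-tetramethylhexadeca-2,6,14-trien-1-yl]-6-methylbenzene-1,4-diol (CNP0319022.2) | CC(C)=CCC[C@@](C)(O)[C@H](O)CC/C(C)=C/CC/C(C)=C/Cc1cc(O)cc(C)c1O | target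

**Totals**
Total step count: 12. Longest linear sequence: 8 steps (steps 1–6, 11, 12); the arene branch is steps 7–10.

**Three steps most likely to fail**

Step 2 (Payne rearrangement with thiolate trapping). The Payne equilibrium of a trisubstituted epoxide lies far on the side of 2, so direct thiolate attack on 2 may compete. The fallback sets both centres by epoxide hydrolysis with inversion instead, sets out from 1 and comes back at 9. Sharpless epoxidation of 1 with D-(−)-diethyl tartrate gives [(2R,3S)-3-methyl-3-(4-methylpent-3-en-1-yl)oxiran-2-yl]methanol F1. TsCl/Et3N/DMAP gives the epoxy tosylate F2. Displacement of the primary tosylate by lithiated propyne 8 (THF/DMPU, −78 → 0 °C) leaves the cis-epoxide intact and gives the epoxy silyl-alkyne F3. Catalytic HClO4 in THF/H2O at 0 °C then opens the epoxide by attack of water at the tertiary carbon with inversion, which gives the (5R,6R) diol 9. The K2CO3/MeOH part of step 4 then delivers 10, so this detour also bypasses steps 3 and 4.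

Step 8 (benzylic mono-bromination of an electron-rich arene). Ring bromination or double bromination may dominate. The fallback brominates an electron-poor diester and exchanges the protecting groups afterwards; it sets out from 14 and comes back at 19. PivCl/pyridine gives 2,6-dimethyl-1,4-phenylene bis(2,2-dimethylpropanoate) F4. NBS/AIBN gives the benzylic bromide F5. Pd(PPh3)4-catalysed coupling with alkenylalane 18, as in step 9, gives the bis-pivalate homoallylic alcohol F6. LiAlH4 in THF at 0 °C removes both pivalates to give the hydroquinone triol F7. t-BuMe2SiCl/imidazole gives the tris-silyl ether F8. PPTS in MeOH then cleaves only the primary alkyl silyl ether and returns 19.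

Step 11 (late alkyl–alkenyl Negishi union of two elaborate fragments). Slow zinc insertion, protonolysis of 21 or sluggish coupling to the hindered vinyl iodide are the risks. The fallback grows the chain linearly and attaches the arene last through the benzyl–alkenyl coupling; it sets out from 13 and comes back at 22. (4-Bromobut-1-yn-1-yl)trimethylsilane and Zn dust give [4-(trimethylsilyl)but-3-yn-1-yl]zinc bromide F9. Pd(dppf)Cl2-catalysed coupling of F9 with 13 gives the silylated dienyne F10. K2CO3/MeOH gives the terminal alkyne F11. A second Me3Al/Cp2ZrCl2 methylalumination gives the E alkenylalane F12, which is coupled in the same flask with benzylic bromide 16 under Pd(PPh3)4 catalysis to give 22.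

**Further compounds**
F1 | step 2 | [(2R,3S)-3-methyl-3-(4-methylpent-3-en-1-yl)oxiran-2-yl]methanol | CC(C)=CCC[C@]1(C)O[C@@H]1CO
F2 | step 2 | [(2R,3S)-3-methyl-3-(4-methylpent-3-en-1-yl)oxiran-2-yl]methyl 4-methylbenzenesulfonate | CC(C)=CCC[C@]1(C)O[C@@H]1COS(=O)(=O)c1ccc(C)cc1
F3 | step 2 | trimethyl{4-[(2R,3S)-3-methyl-3-(4-methylpent-3-en-1-yl)oxiran-2-yl]but-1-yn-1-yl}silane | CC(C)=CCC[C@]1(C)O[C@@H]1CCC#C[Si](C)(C)C
F4 | step 8 | 2,6-dimethyl-1,4-phenylene bis(2,2-dimethylpropanoate) | Cc1cc(OC(=O)C(C)(C)C)cc(C)c1OC(=O)C(C)(C)C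
F5 | step 8 | 2-(bromomethyl)-6-methyl-1,4-phenylene bis(2,2-dimethylpropanoate) | BrCc1cc(OC(=O)C(C)(C)C)cc(C)c1OC(=O)C(C)(C)C
F6 | step 8 | 2-[(2E)-5-hydroxy-3-methylpent-2-en-1-yl]-6-methyl-1,4-phenylene bis(2,2-dimethylpropanoate) | OCC/C(C)=C/Cc1cc(OC(=O)C(C)(C)C)cc(C)c1OC(=O)C(C)(C)C
F7 | step 8 | 2-[(2E)-5-hydroxy-3-methylpent-2-en-1-yl]-6-methylbenzene-1,4-diol | OCC/C(C)=C/Cc1cc(O)cc(C)c1O
F8 | step 8 | 1,4-bis(tert-butyldimethylsilyloxy)-2-[(2E)-5-(tert-butyldimethylsilyloxy)-3-methylpent-2-en-1-yl]-6-methylbenzene | CC(C)(C)[Si](C)(C)OCC/C(C)=C/Cc1cc(O[Si](C)(C)C(C)(C)C)cc(C)c1O[Si](C)(C)C(C)(C)C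
F9 | step 11 | bromo[4-(trimethylsilyl)but-3-yn-1-yl]zinc | Br[Zn]CCC#C[Si](C)(C)C
F10 | step 11 | (5E,9R,10R)-6,10,14-trimethyl-9,10-bis(triethylsilyloxy)-1-(trimethylsilyl)pentadeca-5,13-dien-1-yne | CC(C)=CCC[C@@](C)(O[Si](CC)(CC)CC)[C@H](O[Si](CC)(CC)CC)CC/C(C)=C/CCC#C[Si](C)(C)C
F11 | step 11 | (5E,9R,10R)-6,10,14-trimethyl-9,10-bis(triethylsilyloxy)pentadeca-5,13-dien-1-yne | CC(C)=CCC[C@@](C)(O[Si](CC)(CC)CC)[C@H](O[Si](CC)(CC)CC)CC/C(C)=C/CCC#C
F12 | step 11 | dimethyl[(1E,5E,9R,10R)-2,6,10,14-tetramethyl-9,10-bis(triethylsilyloxy)pentadeca-1,5,13-trien-1-yl]alumane | CC(C)=CCC[C@@](C)(O[Si](CC)(CC)CC)[C@H](O[Si](CC)(CC)CC)CC/C(C)=C/CC/C(C)=C/[Al](C)C
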